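Divide the product on the north-west plateau by the catalyst charged.

| setting | north-west | west | flask |
|---|---|---|---|
| starting material | 0.50 M | 0.50 M | 0.50 M |
| free catalyst | 5 mM | 5 mM | 5.0 mM |
| added ligand | 15 mM | 7.5 mM | 15 mM |
| temperature | 5 °C | −10 °C | 5 °C |
| remark | the very flask that is asked about, followed so far | run made earlier |  |
| time |  |  | 2.5 h |

| north-west: time / min | north-west: product / % | west: time / min | west: product / % |
|---|---|---|---|
| 12.0 | 39.9 | 3.00 | 26.1 |
| 40.0 | 40.5 | 8.00 | 39.1 |
| 80.0 | 40.3 | 15.0 | 43.9 |
| 120 | 38.8 | 20.0 | 45.5 |
| 150 | 41.4 | 30.0 | 46.7 |

(standard deviation of a reading: 1 percentage point)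

- what is taken out of product is counted as made
- additions bring no volume worth counting

- teal: at 2.5 h raise the temperature by 10 K, then wait 5.0 h
- violet: at 2.5 h take out 90 % of the product then present, then wait 5.0 h
- red: at 2.5 h add free catalyst, 100 % of the amount charged, then wait 5.0 h
- grey: change nothing and wait 5.0 h more

1. product, in percent of the starting material first charged, at 2.5 h
2. what to do for the largest gain in product; "none" if nothing gains more than 2 percentage points (teal / violet / red / grey / none)
3. product present, with what was taken out counted in, in percent of the starting material first charged, after teal
4. product present, with what was taken out counted in, in percent of the starting material first charged, after grey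

The north-west flask is flat from its first reading at 12.0 min. I take two amounts, the mean reading of product on that plateau and the free catalyst charged, and their ratio is the catalyst yield, product made per catalyst charged (the turnover number):

plateau product = 0.201 M

catalyst yield = plateau product / free catalyst = 40.2

The west run reads 46.7 at its last reading, a higher yield than the north-west flask's, but it is colder and holds less added ligand. I read the stall in these runs as either an equilibrium or dying catalyst. I commit to dying catalyst, and then a charge of catalyst is worth one yield. So I expect the flask to stay near its plateau under grey, teal and violet. Red, with its fresh charge, should gain: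

gain = catalyst yield × added catalyst / starting material = 40 percentage points

The forecast parts from me at teal and at the choice: it gives 40.2 % now, 36 % after teal, 40.2 % after grey, and chooses violet, on the view that “the simplest reading is an equilibrium that shifts with temperature”.

The simulated flask stands at 40.9 %, and the best choice is red. Red gains 17 points, teal 0 points, violet 0 points and grey 0 points. The flask ends at 40.9 % after teal and at 40.9 % after grey.

    starting material + free catalyst → catalyst intermediate (k = 3.89 /M/s, Ea = 54.0 kJ/mol)
    free catalyst + added ligand ⇌ idle complex (K = 21.0 /M, k = 2.04 /M/s, Ea = 46.0 kJ/mol, ΔH = −36.0 kJ/mol)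
    catalyst intermediate ⇌ free catalyst + product (K = 0.168 M, k = 2.80 /s, Ea = 66.0 kJ/mol, ΔH = 12.0 kJ/mol)
    catalyst intermediate → spent catalyst (k = 0.0303 /s, Ea = 77.0 kJ/mol)
    (constants at 5 °C)

In this flask, spent catalyst stands at 100 % of the catalyst charged at 150 min, while 58 % of the starting material remains. Red gains 17 points where I reckoned 40 points. The neighbour charged with 0.85 M of starting material keeps the same catalyst, so one yield reckons to 23.6 % of its charge. That neighbour gives 29.9 %, a catalyst yield of 50.8.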